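**Retrosynthetic overview**
1. Last disconnection: a retro-[4+2] through C6–C7 and C8–C9 of the upper half opens ring C (C8, C9, C11–C14) together with ring B. This leads to an aryl-fused vinylketene (C6=C5–C10=C9), stored as an 8,8-disubstituted benzocyclobutenone (a temporary four-membered ring), and an ethynyl group (C7≡C8) on C14.
2. Enabling feature: ring B is a 4,4-disubstituted naphthalen-1(4H)-one on aromatic ring A (C6 ketone on C5, C7=C8, quaternary benzylic C9 on C10), with ring C fused on its C8–C9 edge and C8 bonded to quaternary C14.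
3. Before that, the 1,4-dioxane is closed by hetero-Diels–Alder addition of the seco o-quinone to the C3'=C4' enol bond of tingenone (lower half used intact).
4. The benzocyclobutenone comes from an aryl propionitrile and a ring D/E iodide (alkylation, nitrile reduction, Pd-catalysed ring closure); the arene comes from 3,4-dihydroxy-5-methylbenzaldehyde.
5. The ring D/E iodide, with all six stereocentres, comes from 22β-hydroxytingenone by C–C cleavage (ozonolytic excision of rings A/B, oxidative decarboxylation, glycol cleavage of C8–C9). Ring order: D, E and A given, then four-membered ring, dioxane, and B with C (C8–C9 bond last).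

Key step: step 20

Assumption: tingenone, 22β-hydroxytingenone and 3,4-dihydroxy-5-methylbenzaldehyde are taken as purchasable; celastroid atom numbers are used for both halves (primes = lower half); centres that are destroyed or reset later (C8, C9, C21; C6 in a fallback) are carried as epimer mixtures and left undefined in the SMILES.

**Route**

Step 1
Reactants: 1 22β-hydroxytingenone
Product: 2 3,22-bis-O-(methoxymethyl)-22β-hydroxytingenone
Conditions: MOMCl, i-Pr2NEt, n-Bu4NI (cat.), CH2Cl2, 0 → 40 °C
Reagents that add atoms: chloromethyl methyl ether, COCCl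
Why: O-alkylation (MOM acetal formation) of the acidic enolic 3-OH and the hindered 22-OH masks the α-ketol against the later glycol-cleaving oxidants and, unlike a silyl group, cannot migrate to O21; no stereocentre is touched.

Step 2
Reactants: 2 bis-MOM ether
Product: 3 ring C/D/E keto acid (C8 ketone; C9 bearing CH3 and CO2H, the former C10)
Conditions: O3 (excess), CH2Cl2/MeOH, −78 °C; then H2O2, aq. NaHCO3, 0 °C → rt; cold acidic work-up
Reagents that add atoms: ozone, O=[O+][O-]; hydrogen peroxide, OO
Why: Exhaustive (degradative) ozonolysis with oxidative work-up should cleave all four C=C bonds of the quinone methide and the α-dicarbonyl units that result, so that C7=C8 leaves the C8 ketone and C10 stays as CO2H on the untouched quaternary C9, while the saturated rings C–E and their stereocentres are not affected.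

Step 3
Reactants: 3 keto acid
Product: 4 9-acetoxy-8-ketone (C9 epimers)
Conditions: Pb(OAc)4, pyridine (cat.), benzene, 50 °C
Reagents that add atoms: lead tetraacetate, CC(=O)O[Pb](OC(C)=O)(OC(C)=O)OC(C)=O
Why: Oxidative decarboxylation of a β-keto acid by tetravalent lead should give the α-acetoxy ketone only at C9, the carbon that loses CO2, so C9 is oxygenated without enolate chemistry that the C21 ketone would share; the C9 configuration is irrelevant.

Step 4
Reactants: 4 acetoxy ketone
Product: 5 8,9,21-triol (epimers at C8, C9, C21)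
Conditions: LiAlH4, THF, 0 °C → reflux; Na2SO4·10H2O
Reagents that add atoms: none
Why: Hydride reduction of both ketones with reductive removal of the acetate gives the 8,9-glycol and stores the C21 ketone as a carbinol; the new carbinol centres are later destroyed (C8, C9) or re-oxidised (C21).

Step 5
Reactants: 5 triol
Product: 6 8,9-seco keto aldehyde (C14 formyl; C13 3-oxobutyl)
Conditions: Pb(OAc)4, benzene/CH2Cl2, 0 °C
Reagents that add atoms: none
Why: Criegee glycol cleavage of the only free 1,2-diol (O22 is an ether) breaks the C8–C9 bond and opens ring C to the C14 aldehyde and the C9 methyl ketone, with C13, C14 and the ring D/E centres intact.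

Step 6
Reactants: 6 keto aldehyde
Product: 7 C14-ethynyl methyl ketone
Conditions: dimethyl (1-diazo-2-oxopropyl)phosphonate, K2CO3, MeOH, 0 °C → rt
Reagents that add atoms: dimethyl (1-diazo-2-oxopropyl)phosphonate, CC(=O)C(=[N+]=[N-])P(=O)(OC)OC
Why: Ohira–Bestmann (Seyferth–Gilbert) homologation converts the non-enolisable neopentyl aldehyde into the terminal alkyne C8≡C7 under carbonate conditions that should leave the methyl ketone alone.

Step 7
Reactants: 7 methyl ketone
Product: 8 C13 2-acetoxyethyl compound
Conditions: mCPBA, CH2Cl2, reflux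
Reagents that add atoms: 3-chloroperbenzoic acid, OOC(=O)c1cccc(Cl)c1
Why: Baeyer–Villiger oxidation with migration of the primary alkyl group (C11) in preference to methyl excises C9 as an acetate; the masked C21 carbinol cannot compete as a ketone.

Step 8
Reactants: 8 acetate
Product: 9 C13 2-hydroxyethyl compound
Conditions: K2CO3 (cat.), MeOH, rt
Reagents that add atoms: none
Why: Base-catalysed transesterification frees the primary alcohol at C11 without touching the MOM ether or the alkyne.

Step 9
Reactants: 9 diol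
Product: 10 C13 2-iodoethyl compound (ring D/E iodide)
Conditions: I2, PPh3, imidazole, CH2Cl2, 0 °C → rt
Reagents that add atoms: iodine, II
Why: Appel-type iodination is selective for the primary alcohol over the hindered secondary C21 carbinol.

Step 10
Reactants: 11 3,4-dihydroxy-5-methylbenzaldehyde
Product: 12 3,4-bis(methoxymethoxy)-5-methylbenzaldehyde
Conditions: MOMCl, i-Pr2NEt, CH2Cl2, 0 °C → rt
Reagents that add atoms: chloromethyl methyl ether, COCCl
Why: Phenol O-alkylation protects the catechol as base- and hydride-stable acetals that are removed later together with the 22-O-MOM group.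

Step 11
Reactants: 12 bis-MOM aldehyde
Product: 13 2-bromo-4,5-bis(methoxymethoxy)-3-methylbenzaldehyde
Conditions: NBS, DMF, 0 °C → rt
Reagents that add atoms: N-bromosuccinimide, BrN1C(=O)CCC1=O
Why: Electrophilic aromatic bromination should enter para to the unhindered alkoxy group (the future O2), as in 3,4-dialkoxybenzaldehydes, which places bromine on the future C5.

Step 12
Reactants: 13 bromo aldehyde
Product: 14 [2-bromo-4,5-bis(methoxymethoxy)-3-methylphenyl]acetonitrile
Conditions: TosMIC, KOt-Bu, DME, −40 °C; then MeOH, 65 °C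
Reagents that add atoms: tosylmethyl isocyanide, [C-]#[N+]CS(=O)(=O)c1ccc(C)cc1
Why: The van Leusen reductive cyanation converts the aldehyde into the homologous nitrile in one operation (the new carbon becomes C6).

Step 13
Reactants: 14 arylacetonitrile
Product: 15 2-[2-bromo-4,5-bis(methoxymethoxy)-3-methylphenyl]propanenitrile (racemic)
Conditions: LiN(SiMe3)2, THF, −78 °C; MeI
Reagents that add atoms: iodomethane, CI
Why: α-Methylation of the benzylic nitrile anion installs the C9 methyl group; the centre formed is racemic and is reset later.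

Step 14
Reactants: 15 aryl propionitrile; 10 ring D/E iodide
Product: 16 quaternary nitrile (C9 epimers)
Conditions: 15, LiN(SiMe3)2, THF/DMPU, −78 °C; then 10, → rt
Reagents that add atoms: none
Why: SN2 alkylation of the stabilised tertiary benzylic nitrile anion by the primary iodide forms the quaternary C9; the anion is too weak a base to deprotonate the C21 carbinol or the alkyne, and both C9 epimers are used.

Step 15
Reactants: 16 quaternary nitrile
Product: 18 quaternary aldehyde (C9 carrying CH3, CHO, aryl and the C11 chain), via aldimine 17 (not isolated)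
Conditions: i-Bu2AlH, toluene, −78 → −20 °C; then aq. tartaric acid, SiO2, rt
Reagents that add atoms: water, O
Why: Half-reduction of the hindered nitrile with i-Bu2AlH stops at the N-aluminated imine, which mild acid hydrolyses to the non-enolisable aldehyde without loss of the MOM groups.

Step 16
Reactants: 18 quaternary aldehyde
Product: 19 benzocyclobutenone (ring C5–C6(=O)–C9–C10; C21 carbinol)
Conditions: Pd2(dba)3 (cat.), rac-BINAP, Cs2CO3, 1,4-dioxane, 100 °C
Reagents that add atoms: none
Why: Palladium-catalysed intramolecular acylation of the aryl bromide by the aldehyde C–H bond, a reaction type established for α,α-disubstituted (2-bromoaryl)acetaldehydes, should close the four-membered ring; the aldehyde cannot undergo α-arylation, and 100 °C is expected to lie below the onset of electrocyclic opening of the product.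

Step 17
Reactants: 19 benzocyclobutenone carbinol
Product: 20 benzocyclobutenone with C21 ketone
Conditions: Dess–Martin periodinane, CH2Cl2, rt
Reagents that add atoms: none
Why: Dess–Martin oxidation restores the C21 ketone under neutral conditions that should not epimerise C20 or C22.

Step 18
Reactants: 20 MOM-protected benzocyclobutenone
Product: 21 catechol benzocyclobutenone (free O2-H, O3-H and 22-OH)
Conditions: HCl (cat.), MeOH/THF, 40 °C
Reagents that add atoms: none
Why: Acid-catalysed acetal exchange removes all three MOM groups in one operation.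

Step 19
Reactants: 21 catechol benzocyclobutenone; 22 tingenone
Product: 24 seco dimer (cis-fused dioxane; benzocyclobutenone; C14 ethynyl), via o-quinone 23 (not isolated)
Conditions: Ag2O, CH2Cl2, 0 °C → rt, dark
Reagents that add atoms: none
Why: Oxidation of the catechol to the o-quinone and inverse-demand hetero-Diels–Alder addition of its O=C–C=O unit to the electron-rich C3'=C4' enol bond of 22 (a reaction type with precedent for celastroid dimers) should close the cis-fused dioxane; the C6 ketone on C5, para to O2, directs the nucleophilic C4' to O3 and the hemiketal carbon C3' to O2, and since C3'/C4' follow the face of ring A of 22 that is attacked, the required β-face adduct is expected together with its α-face isomer and is separated by chromatography.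

Step 20
Reactants: 24 seco dimer
Product: 26 target CNP0218299.2, via aryl vinylketene 25 (not isolated)
Conditions: PhCl (degassed, 1 mM), 150 °C, sealed tube
Reagents that add atoms: none
Why: Proposed new method: at 150 °C the benzocyclobutenone should open by conrotatory four-electron electrocyclic cleavage of its C6–C9 bond to the aryl-fused vinylketene 25, whose C6=C5–C10=C9 diene is trapped by the tethered C7≡C8 alkyne in an intramolecular [4+2] cycloaddition that re-aromatises ring A and gives the C6 ketone, the C7=C8 bond and the quaternary C9 in one operation; the closest known reaction types are the intramolecular Diels–Alder reactions of o-quinodimethanes made from benzocyclobutenes (steroid ring B/C annulation) and the capture of vinylketenes from cyclobutenones by alkynes. Ring B closes through both new bonds (C6–C7 and C8–C9), and ring C closes through the C8–C9 bond in a type 1 (fused) intramolecular mode over the four-carbon tether C11–C12–C13–C14, this bond being the later one of an asynchronous addition that starts with attack of the terminal alkyne carbon C7 on the ketene carbon C6. The new stereocentre C9 is controlled by C13 and C14: only the chair-like tether that keeps the ring D bonds (C15, C18) equatorial on the forming ring C is accessible, and it places the C9 methyl syn to the C14 methyl, as in the target. The step is stereoconvergent, because C9 of 24 becomes trigonal in 25 and both epimers, through E/Z isomers of 25 that interconvert by reclosure, reach the same transition state. Regiochemistry is fixed by the tether, the [2+2]/benzannulation mode of vinylketenes is excluded because it could not re-aromatise ring A, and capture of the ketene by the free hydroxy groups or by a second molecule is suppressed by high dilution and by the reversibility of the ring opening.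

**Compound list**
1 | 22β-hydroxytingenone | CC1=C(O)C(=O)C=C2C1=CC=C1[C@@]2(C)CC[C@@]2(C)[C@@H]3C[C@@H](C)C(=O)[C@@H](O)[C@]3(C)CC[C@]12C | starting material
2 | 3,22-bis-O-(methoxymethyl)-22β-hydroxytingenone | CC1=C(OCOC)C(=O)C=C2C1=CC=C1[C@@]2(C)CC[C@@]2(C)[C@@H]3C[C@@H](C)C(=O)[C@@H](OCOC)[C@]3(C)CC[C@]12C | intermediate
3 | ring C/D/E keto acid (C8 ketone; C9 with CH3 and CO2H; C21 ketone; 22β-OMOM) | O=C1[C@](C)(C(=O)O)CC[C@@]2(C)[C@@H]3C[C@@H](C)C(=O)[C@@H](OCOC)[C@]3(C)CC[C@]12C | intermediate
4 | 9-acetoxy-8-ketone (C9 epimers) | O=C1C(C)(OC(C)=O)CC[C@@]2(C)[C@@H]3C[C@@H](C)C(=O)[C@@H](OCOC)[C@]3(C)CC[C@]12C | intermediate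
5 | 8,9,21-triol (22β-OMOM; epimers at C8, C9, C21) | OC1C(C)(O)CC[C@@]2(C)[C@@H]3C[C@@H](C)C(O)[C@@H](OCOC)[C@]3(C)CC[C@]12C | intermediate
6 | 8,9-seco keto aldehyde (rings D/E; C14 formyl; C13 3-oxobutyl; C21 carbinol) | CC(=O)CC[C@@]1(C)[C@@H]2C[C@@H](C)C(O)[C@@H](OCOC)[C@]2(C)CC[C@]1(C)C=O | intermediate
7 | C14-ethynyl methyl ketone | CC(=O)CC[C@@]1(C)[C@@H]2C[C@@H](C)C(O)[C@@H](OCOC)[C@]2(C)CC[C@]1(C)C#C | intermediate
8 | C13 2-acetoxyethyl compound | CC(=O)OCC[C@@]1(C)[C@@H]2C[C@@H](C)C(O)[C@@H](OCOC)[C@]2(C)CC[C@]1(C)C#C | intermediate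
9 | C13 2-hydroxyethyl compound | OCC[C@@]1(C)[C@@H]2C[C@@H](C)C(O)[C@@H](OCOC)[C@]2(C)CC[C@]1(C)C#C | intermediate
10 | ring D/E iodide (C13 2-iodoethyl; C14 ethynyl) | ICC[C@@]1(C)[C@@H]2C[C@@H](C)C(O)[C@@H](OCOC)[C@]2(C)CC[C@]1(C)C#C | intermediate
11 | 3,4-dihydroxy-5-methylbenzaldehyde | Cc1cc(C=O)cc(O)c1O | starting material
12 | 3,4-bis(methoxymethoxy)-5-methylbenzaldehyde | Cc1cc(C=O)cc(OCOC)c1OCOC | intermediate
13 | 2-bromo-4,5-bis(methoxymethoxy)-3-methylbenzaldehyde | Cc1c(Br)c(C=O)cc(OCOC)c1OCOC | intermediate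
14 | [2-bromo-4,5-bis(methoxymethoxy)-3-methylphenyl]acetonitrile | Cc1c(Br)c(CC#N)cc(OCOC)c1OCOC | intermediate
15 | 2-[2-bromo-4,5-bis(methoxymethoxy)-3-methylphenyl]propanenitrile (racemic) | Cc1c(Br)c(C(C)C#N)cc(OCOC)c1OCOC | intermediate
16 | quaternary nitrile (C9 epimers) | Cc1c(Br)c(C(C)(C#N)CC[C@@]2(C)[C@@H]3C[C@@H](C)C(O)[C@@H](OCOC)[C@]3(C)CC[C@]2(C)C#C)cc(OCOC)c1OCOC | intermediate
17 | aldimine of 18 | Cc1c(Br)c(C(C)(C=N)CC[C@@]2(C)[C@@H]3C[C@@H](C)C(O)[C@@H](OCOC)[C@]3(C)CC[C@]2(C)C#C)cc(OCOC)c1OCOC | intermediate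
18 | quaternary aldehyde | Cc1c(Br)c(C(C)(C=O)CC[C@@]2(C)[C@@H]3C[C@@H](C)C(O)[C@@H](OCOC)[C@]3(C)CC[C@]2(C)C#C)cc(OCOC)c1OCOC | intermediate
19 | benzocyclobutenone, C21 carbinol, three MOM groups | Cc1c2C(=O)C(C)(CC[C@@]3(C)[C@@H]4C[C@@H](C)C(O)[C@@H](OCOC)[C@]4(C)CC[C@]3(C)C#C)c2cc(OCOC)c1OCOC | intermediate
20 | benzocyclobutenone, C21 ketone, three MOM groups | Cc1c2C(=O)C(C)(CC[C@@]3(C)[C@@H]4C[C@@H](C)C(=O)[C@@H](OCOC)[C@]4(C)CC[C@]3(C)C#C)c2cc(OCOC)c1OCOC | intermediate
21 | catechol benzocyclobutenone | Cc1c2C(=O)C(C)(CC[C@@]3(C)[C@@H]4C[C@@H](C)C(=O)[C@@H](O)[C@]4(C)CC[C@]3(C)C#C)c2cc(O)c1O | intermediate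
22 | tingenone | CC1=C(O)C(=O)C=C2C1=CC=C1[C@@]2(C)CC[C@@]2(C)[C@@H]3C[C@@H](C)C(=O)C[C@]3(C)CC[C@]12C | starting material
23 | o-quinone of 21 | CC1=C2C(=O)C(C)(CC[C@@]3(C)[C@@H]4C[C@@H](C)C(=O)[C@@H](O)[C@]4(C)CC[C@]3(C)C#C)C2=CC(=O)C1=O | intermediate
24 | seco dimer (hetero-Diels–Alder adduct) | Cc1c2c(cc3c1C(=O)C3(C)CC[C@@]1(C)[C@@H]4C[C@@H](C)C(=O)[C@@H](O)[C@]4(C)CC[C@]1(C)C#C)O[C@@]1(O)C(=O)C=C3C(=CC=C4[C@@]3(C)CC[C@@]3(C)[C@@H]5C[C@@H](C)C(=O)C[C@]5(C)CC[C@]43C)[C@@]1(C)O2 | intermediate
25 | aryl vinylketene | CC1=C2C(=CC(=C(C)CC[C@@]3(C)[C@@H]4C[C@@H](C)C(=O)[C@@H](O)[C@]4(C)CC[C@]3(C)C#C)C1=C=O)O[C@@]1(O)C(=O)C=C3C(=CC=C4[C@@]3(C)CC[C@@]3(C)[C@@H]5C[C@@H](C)C(=O)C[C@]5(C)CC[C@]43C)[C@@]1(C)O2 | intermediate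
26 | CNP0218299.2 | Cc1c2c(cc3c1C(=O)C=C1[C@@]3(C)CC[C@@]3(C)[C@@H]4C[C@@H](C)C(=O)[C@@H](O)[C@]4(C)CC[C@]13C)O[C@@]1(O)C(=O)C=C3C(=CC=C4[C@@]3(C)CC[C@@]3(C)[C@@H]5C[C@@H](C)C(=O)C[C@]5(C)CC[C@]43C)[C@@]1(C)O2 | target

**Step count and risks**
Total steps: 20. Longest linear sequence: 16 steps (steps 1–9, then 14–20).

Steps most likely to fail:

1. Step 20 (Proposed new method). The ring opening may need a temperature at which the trienone/hemiketal half degrades, the transient ketene may be intercepted by hydroxy groups or dimerise, or the tether may close through a boat-like arrangement and give the C9 epimer. The fallback uses known chemistry, sets out from 20 and returns at 26. NaBH4 (MeOH/CH2Cl2, −78 °C) should reduce the strained four-ring ketone in preference to the hindered C21 ketone and give the benzocyclobutenol F1 (C6 epimers). Cleavage of the MOM acetals (TMSOTf, 2,2'-bipyridyl, CH2Cl2, 0 °C; then H2O) gives the catechol benzocyclobutenol F2. Ag2O in the presence of 22 should give, by way of the o-quinone F3, the hetero-Diels–Alder adduct F4. Heating F4 in toluene at 110 °C opens the benzocyclobutenol to the hydroxy-o-quinodimethane F5, whose intramolecular Diels–Alder reaction with the alkyne should give the 6-hydroxy pentacycle F6. MnO2 oxidation of the benzylic, allylic 6-carbinol then gives 26.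

2. Step 2. Over-oxidation (MOM acetal, tertiary C–H), incomplete cleavage of the electron-poor enone stages, or decarboxylation of the β-keto acid during work-up may occur. The fallback sets out from 2 and returns at 3. NaBH4 (THF/MeOH, 0 °C) should aromatise ring A by 1,6-hydride addition, and reduce C21, to give the phenol F7. RuCl3 (cat.)/NaIO4 (CCl4/MeCN/H2O) then degrades the electron-rich arene to the C9 carboxylic acid, cleaves C7=C8 to the C8 ketone and re-oxidises C21, which gives 3.

3. Step 3. The lead-mediated decarboxylation may end in elimination to an enone or in simple protodecarboxylation, which would bring back the two-ketone selectivity problem. The fallback sets out from 3 and returns at 5. The acid is converted (N-hydroxypyridine-2-thione, DCC, dark) into the Barton ester F8. Visible-light decarboxylation under O2 with t-BuSH gives the 9-hydroperoxide F9. P(OMe)3 reduces it to the 9-hydroxy-8-ketone F10. LiAlH4 then gives 5.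

Further compounds
F1 | step 20 | benzocyclobutenol, C21 ketone, three MOM groups (C6 epimers) | Cc1c2C(O)C(C)(CC[C@@]3(C)[C@@H]4C[C@@H](C)C(=O)[C@@H](OCOC)[C@]4(C)CC[C@]3(C)C#C)c2cc(OCOC)c1OCOC
F2 | step 20 | catechol benzocyclobutenol | Cc1c2C(O)C(C)(CC[C@@]3(C)[C@@H]4C[C@@H](C)C(=O)[C@@H](O)[C@]4(C)CC[C@]3(C)C#C)c2cc(O)c1O
F3 | step 20 | o-quinone of F2 | CC1=C2C(O)C(C)(CC[C@@]3(C)[C@@H]4C[C@@H](C)C(=O)[C@@H](O)[C@]4(C)CC[C@]3(C)C#C)C2=CC(=O)C1=O
F4 | step 20 | benzocyclobutenol seco dimer | Cc1c2c(cc3c1C(O)C3(C)CC[C@@]1(C)[C@@H]4C[C@@H](C)C(=O)[C@@H](O)[C@]4(C)CC[C@]1(C)C#C)O[C@@]1(O)C(=O)C=C3C(=CC=C4[C@@]3(C)CC[C@@]3(C)[C@@H]5C[C@@H](C)C(=O)C[C@]5(C)CC[C@]43C)[C@@]1(C)O2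
F5 | step 20 | hydroxy-o-quinodimethane | CC1=C2C(=CC(=C(C)CC[C@@]3(C)[C@@H]4C[C@@H](C)C(=O)[C@@H](O)[C@]4(C)CC[C@]3(C)C#C)C1=CO)O[C@@]1(O)C(=O)C=C3C(=CC=C4[C@@]3(C)CC[C@@]3(C)[C@@H]5C[C@@H](C)C(=O)C[C@]5(C)CC[C@]43C)[C@@]1(C)O2
F6 | step 20 | 6-hydroxy pentacycle (6-deoxo-6-hydroxy target, C6 epimers) | Cc1c2c(cc3c1C(O)C=C1[C@@]3(C)CC[C@@]3(C)[C@@H]4C[C@@H](C)C(=O)[C@@H](O)[C@]4(C)CC[C@]13C)O[C@@]1(O)C(=O)C=C3C(=CC=C4[C@@]3(C)CC[C@@]3(C)[C@@H]5C[C@@H](C)C(=O)C[C@]5(C)CC[C@]43C)[C@@]1(C)O2
F7 | step 2 | ring A phenol (2-OH, 3-OMOM, C6 methylene, C7=C8, C21 carbinol, 22β-OMOM) | Cc1c(OCOC)c(O)cc2c1CC=C1[C@@]2(C)CC[C@@]2(C)[C@@H]3C[C@@H](C)C(O)[C@@H](OCOC)[C@]3(C)CC[C@]12C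
F8 | step 3 | Barton ester of 3 | O=C1[C@](C)(C(=O)On3ccccc3=S)CC[C@@]2(C)[C@@H]3C[C@@H](C)C(=O)[C@@H](OCOC)[C@]3(C)CC[C@]12C
F9 | step 3 | 9-hydroperoxy-8-ketone (C9 epimers) | O=C1C(C)(OO)CC[C@@]2(C)[C@@H]3C[C@@H](C)C(=O)[C@@H](OCOC)[C@]3(C)CC[C@]12C
F10 | step 3 | 9-hydroxy-8-ketone (C9 epimers) | O=C1C(C)(O)CC[C@@]2(C)[C@@H]3C[C@@H](C)C(=O)[C@@H](OCOC)[C@]3(C)CC[C@]12C
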